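**Retrosynthetic overview**

1. Comments use daucane positions: C1 (quaternary ring-fusion carbon with methyl), C4 (carbinol with isopropyl), C5 (ring-fusion CH), C6 (aroyloxy carbon), C8=C9 (olefin), C10 (isovaleryloxy carbon).
2. Target ⇐ phenol unmasking ⇐ C10–O bond by direct allylic C–H acyloxylation of the C8=C9 olefin with isovaleric acid ⇐ 6-O-aroyl diol.
3. Seven-membered ring ⇐ ring-closing metathesis (C8=C9) of an allyl/methallyl diene; C6 carbinol ⇐ reagent-controlled methallylboration of a C6 aldehyde.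
4. C1 quaternary centre and C5 ⇐ 1,2-allylation, then anionic oxy-Cope rearrangement of a cyclopentene carbaldehyde.
5. Five-membered ring and C4 carbinol ⇐ ozonolysis/aldol ring contraction of (R)-terpinen-4-ol; ring order: five-membered ring first (step 2), seven-membered ring second (step 6).

Assumption: commercial (R)-(−)-terpinen-4-ol (compound 1) is used as a single enantiomer (enantio-enriched lots are upgraded before use); its carbinol carbon becomes C4 of the target unchanged.

**Route**

Step 1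
Reactants: 1 (R)-terpinen-4-ol
Product: 3 (3R)-3-hydroxy-6-oxo-3-(propan-2-yl)heptanal, via secondary ozonide 2 (not isolated)
Conditions: O3, CH2Cl2, −78 °C; then Me2S, −78 °C → rt
Reagents that add atoms: ozone, O=[O+][O-]
Why: Ozonolysis (Criegee mechanism) cleaves the only C=C bond to the keto-aldehyde after reductive work-up, and the tertiary carbinol centre is not touched.

Step 2
Reactants: 3 (3R)-3-hydroxy-6-oxo-3-(propan-2-yl)heptanal
Product: 4 (5S)-5-hydroxy-2-methyl-5-(propan-2-yl)cyclopent-1-ene-1-carbaldehyde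
Conditions: piperidine (0.3 equiv), AcOH (0.3 equiv), toluene, 4 Å sieves, rt → 50 °C
Reagents that add atoms: none
Why: Intramolecular enamine aldol condensation (aldehyde enamine onto the methyl ketone, five-membered ring closure, then dehydration), the ring contraction that is standard for the limonene-derived keto-aldehyde, gives the enal without involving the carbinol centre.

Step 3
Reactants: 4 (5S)-5-hydroxy-2-methyl-5-(propan-2-yl)cyclopent-1-ene-1-carbaldehyde; 5 allyl bromide
Product: 6 (1S)-2-(1-hydroxybut-3-en-1-yl)-3-methyl-1-(propan-2-yl)cyclopent-2-en-1-ol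
Conditions: Zn dust, THF/sat. aq NH4Cl, 0 °C → rt
Reagents that add atoms: allyl bromide (compound 5), C=CCBr
Why: Zinc-mediated Barbier allylation adds 1,2 to the hindered enal and tolerates the free tertiary alcohol; the new carbinol centre is formed without control because it becomes sp2 in step 4.

Step 4
Reactants: 6 (1S)-2-(1-hydroxybut-3-en-1-yl)-3-methyl-1-(propan-2-yl)cyclopent-2-en-1-ol
Product: 8 (1R,2S,5R)-2-hydroxy-5-methyl-2-(propan-2-yl)-5-(prop-2-en-1-yl)cyclopentane-1-carbaldehyde, via dipotassium enolate 7 (not isolated)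
Conditions: KH (2.5 equiv), 18-crown-6 (2.5 equiv), THF, 0 °C → rt; inverse quench into AcOH/THF, −78 °C
Reagents that add atoms: none
Why: Anionic oxy-Cope rearrangement ([3,3], chair transition state) moves the allyl group to C1 on the face opposite the isopropyl group (cis to the C4 oxygen) and so sets the quaternary centre, and kinetic protonation of the aldehyde enolate from the same less hindered face (opposite isopropyl and methyl, relayed by the C4 hydroxyl) sets C5 with its hydrogen trans to the C1 methyl group.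

Step 5
Reactants: 8 (1R,2S,5R)-2-hydroxy-5-methyl-2-(propan-2-yl)-5-(prop-2-en-1-yl)cyclopentane-1-carbaldehyde; 9 2-methylallylmagnesium chloride
Product: 11 (1S,2S,3R)-2-[(1R)-1-hydroxy-3-methylbut-3-en-1-yl]-3-methyl-1-(propan-2-yl)-3-(prop-2-en-1-yl)cyclopentan-1-ol, via diisopinocampheylborinate 10 (not isolated)
Conditions: (+)-Ipc2BOMe [(+)-B-methoxydiisopinocampheylborane], 9, Et2O, −78 °C → rt; then 8, −78 °C; then NaOH, H2O2, 0 °C → rt
Reagents that add atoms: 2-methylallylmagnesium chloride (compound 9), CC(=C)C[Mg]Cl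
Why: Brown allylboration through a closed six-membered chair transition state, in which the isopinocampheyl groups derived from (−)-α-pinene direct the methallyl group to the re face of the aldehyde, gives the (R)-carbinol at C6 and is matched with Felkin–Anh attack anti to the C4 carbon.

Step 6
Reactants: 11 (1S,2S,3R)-2-[(1R)-1-hydroxy-3-methylbut-3-en-1-yl]-3-methyl-1-(propan-2-yl)-3-(prop-2-en-1-yl)cyclopentan-1-ol
Product: 12 (3S,3aS,4R,8aR)-6,8a-dimethyl-3-(propan-2-yl)-1,2,3,3a,4,5,8,8a-octahydroazulene-3,4-diol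
Conditions: second-generation Grubbs catalyst (H2IMes)(PCy3)Cl2Ru=CHPh (5 mol %), CH2Cl2 (0.005 M), 40 °C
Reagents that add atoms: none
Why: Ring-closing metathesis of the monosubstituted and the 1,1-disubstituted olefin closes the trans-fused seven-membered ring with the trisubstituted C8=C9 double bond, and no stereocentre is affected.

Step 7
Reactants: 12 (3S,3aS,4R,8aR)-6,8a-dimethyl-3-(propan-2-yl)-1,2,3,3a,4,5,8,8a-octahydroazulene-3,4-diol; 13 4-(acetyloxy)benzoyl chloride
Product: 14 (3S,3aS,4R,8aR)-3-hydroxy-6,8a-dimethyl-3-(propan-2-yl)-1,2,3,3a,4,5,8,8a-octahydroazulen-4-yl 4-(acetyloxy)benzoate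
Conditions: pyridine, DMAP (0.2 equiv), CH2Cl2, 0 °C → rt
Reagents that add atoms: 4-(acetyloxy)benzoyl chloride (compound 13), CC(=O)Oc1ccc(cc1)C(Cl)=O
Why: DMAP-catalysed acylation (nucleophilic catalysis) esterifies the secondary C6 alcohol with retention, while the hindered tertiary C4 alcohol does not react.

Step 8
Reactants: 14 (3S,3aS,4R,8aR)-3-hydroxy-6,8a-dimethyl-3-(propan-2-yl)-1,2,3,3a,4,5,8,8a-octahydroazulen-4-yl 4-(acetyloxy)benzoate; 15 3-methylbutanoic acid
Product: 16 (3S,3aS,4R,8R,8aS)-4-{[4-(acetyloxy)benzoyl]oxy}-3-hydroxy-6,8a-dimethyl-3-(propan-2-yl)-1,2,3,3a,4,5,8,8a-octahydroazulen-8-yl 3-methylbutanoate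
Conditions: CuOAc (10 mol %), 2,2'-bis(2-oxazoline) (12 mol %), N-fluorobenzenesulfonimide (1.5 equiv), 15 (4 equiv), Li2CO3 (1 equiv), PhCl, 30 °C
Reagents that add atoms: 3-methylbutanoic acid (compound 15), CC(C)CC(O)=O
Why: Proposed new method: copper-catalysed radical-relay allylic C–H acyloxylation of an internal trisubstituted cycloalkene with a free carboxylic acid, in which monovalent copper reduces N-fluorobenzenesulfonimide to a copper-bound sulfonimidyl radical that abstracts a C10 hydrogen (C7–H is deactivated by the neighbouring acyloxy group, the C14 methyl C–H is primary, and C10–H abstraction gives the most substituted allyl radical), the allyl radical is trapped by divalent copper isovalerate, and C–O reductive elimination from trivalent copper takes place at the secondary terminus C10 on the face opposite the C1 methyl group, helped by a hydrogen bond from the cis C4 hydroxyl, which sets C10 as (R) and keeps the C8=C9 double bond; the closest known reaction types are the Kharasch–Sosnovsky allylic acyloxylation with peresters and the copper/N-fluorobenzenesulfonimide radical-relay allylic C–H cyanation and benzylic C–H etherification.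

Step 9
Reactants: 16 (3S,3aS,4R,8R,8aS)-4-{[4-(acetyloxy)benzoyl]oxy}-3-hydroxy-6,8a-dimethyl-3-(propan-2-yl)-1,2,3,3a,4,5,8,8a-octahydroazulen-8-yl 3-methylbutanoate
Product: 17 (3S,3aS,4R,8R,8aS)-3-hydroxy-4-[(4-hydroxybenzoyl)oxy]-6,8a-dimethyl-3-(propan-2-yl)-1,2,3,3a,4,5,8,8a-octahydroazulen-8-yl 3-methylbutanoate
Conditions: pyrrolidine (3 equiv), CH2Cl2, 0 °C
Reagents that add atoms: none
Why: Aminolysis of the phenolic acetate by pyrrolidine is far faster than attack on the two hindered alkyl esters, so the phenol is freed chemoselectively without touching any stereocentre.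

**Compound list**

1 | (R)-terpinen-4-ol, (1R)-4-methyl-1-(propan-2-yl)cyclohex-3-en-1-ol | CC1=CC[C@@](O)(C(C)C)CC1 | starting material
2 | secondary ozonide, (4R)-1-methyl-4-(propan-2-yl)-7,8,9-trioxabicyclo[4.2.1]nonan-4-ol (ozonide carbons as formed) | CC12CC[C@](O)(C(C)C)CC(O1)OO2 | intermediate
3 | (3R)-3-hydroxy-6-oxo-3-(propan-2-yl)heptanal | O=CC[C@@](O)(C(C)C)CCC(C)=O | intermediate
4 | (5S)-5-hydroxy-2-methyl-5-(propan-2-yl)cyclopent-1-ene-1-carbaldehyde | CC1=C(C=O)[C@@](O)(C(C)C)CC1 | intermediate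
5 | allyl bromide (3-bromoprop-1-ene) | C=CCBr | starting material
6 | (1S)-2-(1-hydroxybut-3-en-1-yl)-3-methyl-1-(propan-2-yl)cyclopent-2-en-1-ol (both epimers at the side-chain carbinol) | CC1=C(C(O)CC=C)[C@@](O)(C(C)C)CC1 | intermediate
7 | dipotassium enolate, dipotassium (1S,3R)-3-methyl-2-(oxidomethylidene)-1-(propan-2-yl)-3-(prop-2-en-1-yl)cyclopentan-1-olate | C=CC[C@@]1(C)CC[C@]([O-])(C(C)C)C1=C[O-].[K+].[K+] | intermediate
8 | (1R,2S,5R)-2-hydroxy-5-methyl-2-(propan-2-yl)-5-(prop-2-en-1-yl)cyclopentane-1-carbaldehyde (allyl cis to OH, CHO trans to OH) | C=CC[C@@]1(C)CC[C@](O)(C(C)C)[C@@H]1C=O | intermediate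
9 | 2-methylallylmagnesium chloride | CC(=C)C[Mg]Cl | starting material
10 | diisopinocampheylborinate, (1R)-1-[(1S,2S,5R)-2-hydroxy-5-methyl-2-(propan-2-yl)-5-(prop-2-en-1-yl)cyclopentyl]-3-methylbut-3-en-1-yl diisopinocampheylborinate (isopinocampheyl groups as in (+)-isopinocampheol) | C=CC[C@@]1(C)CC[C@](O)(C(C)C)[C@@H]1[C@H](OB([C@H]2C[C@H]3C[C@H](C3(C)C)[C@@H]2C)[C@H]2C[C@H]3C[C@H](C3(C)C)[C@@H]2C)CC(C)=C | intermediate
11 | (1S,2S,3R)-2-[(1R)-1-hydroxy-3-methylbut-3-en-1-yl]-3-methyl-1-(propan-2-yl)-3-(prop-2-en-1-yl)cyclopentan-1-ol | C=CC[C@@]1(C)CC[C@](O)(C(C)C)[C@@H]1[C@H](O)CC(C)=C | intermediate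
12 | (3S,3aS,4R,8aR)-6,8a-dimethyl-3-(propan-2-yl)-1,2,3,3a,4,5,8,8a-octahydroazulene-3,4-diol | CC1=CC[C@@]2(C)CC[C@](O)(C(C)C)[C@@H]2[C@H](O)C1 | intermediate
13 | 4-(acetyloxy)benzoyl chloride | CC(=O)Oc1ccc(cc1)C(Cl)=O | starting material
14 | (3S,3aS,4R,8aR)-3-hydroxy-6,8a-dimethyl-3-(propan-2-yl)-1,2,3,3a,4,5,8,8a-octahydroazulen-4-yl 4-(acetyloxy)benzoate | CC1=CC[C@@]2(C)CC[C@](O)(C(C)C)[C@@H]2[C@H](OC(=O)c2ccc(OC(C)=O)cc2)C1 | intermediate
15 | 3-methylbutanoic acid (isovaleric acid) | CC(C)CC(O)=O | starting material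
16 | (3S,3aS,4R,8R,8aS)-4-{[4-(acetyloxy)benzoyl]oxy}-3-hydroxy-6,8a-dimethyl-3-(propan-2-yl)-1,2,3,3a,4,5,8,8a-octahydroazulen-8-yl 3-methylbutanoate | CC1=C[C@@H](OC(=O)CC(C)C)[C@@]2(C)CC[C@](O)(C(C)C)[C@@H]2[C@H](OC(=O)c2ccc(OC(C)=O)cc2)C1 | intermediate
17 | (3S,3aS,4R,8R,8aS)-3-hydroxy-4-[(4-hydroxybenzoyl)oxy]-6,8a-dimethyl-3-(propan-2-yl)-1,2,3,3a,4,5,8,8a-octahydroazulen-8-yl 3-methylbutanoate | CC1=C[C@@H](OC(=O)CC(C)C)[C@@]2(C)CC[C@](O)(C(C)C)[C@@H]2[C@H](OC(=O)c2ccc(O)cc2)C1 | target

**Step count and risks**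

Total steps: 9. Longest linear sequence: 9 steps (1 → 17); compounds 5, 9, 13 and 15 are used as bought.

The three steps most likely to fail:

1. Step 8 (the new C–H acyloxylation). Site selectivity (C10 against C7 and the C14 methyl), facial selectivity, and competition from the cis C4 hydroxyl (cyclic ether formation) are untested. Fallback with known chemistry, setting out from 14 and returning at 16: allylic oxidation of 14 with t-BuOOH and catalytic dirhodium tetrakis(caprolactamate), Rh2(cap)4, with K2CO3 in CH2Cl2 oxidises the CH2 between the olefinic CH and the quaternary carbon and gives the 8-oxo enone F1. Corey–Bakshi–Shibata reduction with BH3·SMe2 and (S)-2-methyl-CBS-oxazaborolidine, with the quaternary C8a side as the large group, gives the (8R)-allylic alcohol F2. Acylation with 3-methylbutanoic anhydride, DMAP and pyridine gives 16.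

2. Step 4 (oxy-Cope and enolate protonation). The face of allyl transfer and of C5 protonation rests on steric arguments, and the β-hydroxy aldehyde 8 can open by retro-aldol if base and aldehyde coexist. Fallback setting out from 4 and returning at 8: Luche reduction of 4 (NaBH4, CeCl3·7H2O, MeOH) gives the allylic diol F3. Johnson–Claisen rearrangement (triethyl orthoacetate, catalytic propanoic acid, xylene, 140 °C) puts the acetate unit on C1, and only the isomer with this unit cis to the C4 hydroxyl can close to the bridged lactone F4, so the quaternary centre is secured by ring formation. Hydroboration–oxidation of the exocyclic methylene (9-BBN, then NaBO3·4H2O) from the lactone-bridge face gives the hydroxymethyl lactone F5, with the C5 hydrogen cis to the C4 oxygen. Reduction with (i-Bu)2AlH at −78 °C gives the lactol F6. Wittig methylenation (Ph3P=CH2, THF) opens it to the allyl diol F7. Oxidation of the primary alcohol with TEMPO and PhI(OAc)2 gives 8.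

3. Step 2 (aldol condensation of a free β-hydroxy aldehyde). Retro-aldol cleavage or β-elimination of the tertiary hydroxyl can compete with ring closure. Fallback setting out from 1 and returning at 4: silylation of 1 (Et3SiOTf, 2,6-lutidine, CH2Cl2) gives the silyl ether F8. Ozonolysis (O3, CH2Cl2, −78 °C; Me2S) gives the silyloxy keto-aldehyde F9. The same piperidine/AcOH condensation gives the silyloxy enal F10. Bu4NF in THF removes the silyl group and gives 4.

Further compounds
F1 | step 8 | 8-oxo enone, (3S,3aS,4R,8aS)-3-hydroxy-6,8a-dimethyl-8-oxo-3-(propan-2-yl)-1,2,3,3a,4,5,8,8a-octahydroazulen-4-yl 4-(acetyloxy)benzoate | CC1=CC(=O)[C@@]2(C)CC[C@](O)(C(C)C)[C@@H]2[C@H](OC(=O)c2ccc(OC(C)=O)cc2)C1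
F2 | step 8 | (8R)-allylic alcohol, (3S,3aS,4R,8R,8aS)-3,8-dihydroxy-6,8a-dimethyl-3-(propan-2-yl)-1,2,3,3a,4,5,8,8a-octahydroazulen-4-yl 4-(acetyloxy)benzoate | CC1=C[C@@H](O)[C@@]2(C)CC[C@](O)(C(C)C)[C@@H]2[C@H](OC(=O)c2ccc(OC(C)=O)cc2)C1
F3 | step 4 | allylic diol, (1S)-2-(hydroxymethyl)-3-methyl-1-(propan-2-yl)cyclopent-2-en-1-ol | CC1=C(CO)[C@@](O)(C(C)C)CC1
F4 | step 4 | bridged lactone, (1S,5R)-5-methyl-8-methylidene-1-(propan-2-yl)-2-oxabicyclo[3.2.1]octan-3-one | O=C1C[C@@]2(C)CC[C@](O1)(C(C)C)C2=C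
F5 | step 4 | hydroxymethyl lactone, (1S,5R,8S)-8-(hydroxymethyl)-5-methyl-1-(propan-2-yl)-2-oxabicyclo[3.2.1]octan-3-one | O=C1C[C@@]2(C)CC[C@](O1)(C(C)C)[C@@H]2CO
F6 | step 4 | lactol, (1S,5R,8S)-8-(hydroxymethyl)-5-methyl-1-(propan-2-yl)-2-oxabicyclo[3.2.1]octan-3-ol (both anomers) | OC1C[C@@]2(C)CC[C@](O1)(C(C)C)[C@@H]2CO
F7 | step 4 | allyl diol, (1S,2S,3R)-2-(hydroxymethyl)-3-methyl-1-(propan-2-yl)-3-(prop-2-en-1-yl)cyclopentan-1-ol | C=CC[C@@]1(C)CC[C@](O)(C(C)C)[C@@H]1CO
F8 | step 2 | silyl ether, triethyl{[(1R)-4-methyl-1-(propan-2-yl)cyclohex-3-en-1-yl]oxy}silane | CC1=CC[C@@](O[Si](CC)(CC)CC)(C(C)C)CC1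
F9 | step 2 | silyloxy keto-aldehyde, (3R)-6-oxo-3-(propan-2-yl)-3-[(triethylsilyl)oxy]heptanal | O=CC[C@@](O[Si](CC)(CC)CC)(C(C)C)CCC(C)=O
F10 | step 2 | silyloxy enal, (5S)-2-methyl-5-(propan-2-yl)-5-[(triethylsilyl)oxy]cyclopent-1-ene-1-carbaldehyde | CC1=C(C=O)[C@@](O[Si](CC)(CC)CC)(C(C)C)CC1
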